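The route cuts the dodecatrienyl chain on both sides of its central alkene. C6=C7 is a bare cis CH=CH unit held between the E-alkenes C4=C5 and C8=C9, so it is taken as one molecule of acetylene. In one flask an (E)-pentenyl cuprate (C8–C12) adds syn to acetylene (C7–C8 bond, Z geometry) and the resulting dienyl metal is cross-coupled, with zinc and palladium, to an (E)-alkenyl iodide (C1–C5; C5–C6 bond). That iodide already carries the glycerol as the acetonide ether of (R)-solketal, the source of the only stereocentre. The route builds no ring: the benzene ring is bought, and its ester is attached last under neutral, largely enzymatic conditions.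

Key step: step 5

Remark: chain carbons are numbered C1 (OCH2) to C12 (CH3); the glycerol carbon of the target is (S), that of a 1-O-alkyl-2-O-aroyl-sn-glycerol, and the given structures needed no correction; from step 5 onward all trienes should be handled under argon, away from light, and concentrated below 30 °C.

Step 1
Reactants: 1 pent-4-yn-1-ol
Product: 2 pent-4-yn-1-yl 4-methylbenzenesulfonate
Conditions: TsCl (1.1 equiv), Et3N (1.5 equiv), DMAP (5 mol %), CH2Cl2, 0 °C to rt
Reagents that add atoms: tosyl chloride, Cc1ccc(cc1)S(Cl)(=O)=O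
Why: Sulfonylation (tosylation) of an unhindered primary alcohol is fast under amine base with DMAP catalysis and leaves the terminal alkyne untouched.

Step 2
Reactants: 3 (R)-solketal; 2 pent-4-yn-1-yl 4-methylbenzenesulfonate
Product: 5 (R)-2,2-dimethyl-4-[(pent-4-yn-1-yloxy)methyl]-1,3-dioxolane, via solketal sodium alkoxide 4 (not isolated)
Conditions: 3 (1.25 equiv), NaH (1.15 equiv), THF–DMF (4:1), 0 °C to rt; then 2 (1.0 equiv), Bu4NI (5 mol %), rt to 40 °C
Reagents that add atoms: none
Why: Williamson ether synthesis, in which the primary alkoxide displaces the primary tosylate by SN2 (through the iodide formed in situ) while the alcohol is kept in excess over NaH so that no hydride remains to attack the alkyne C–H; only the exocyclic O–H bond is broken, so the stereocentre is untouched.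

Step 3
Reactants: 5 (R)-2,2-dimethyl-4-[(pent-4-yn-1-yloxy)methyl]-1,3-dioxolane
Product: 7 (R)-4-({[(4E)-5-iodopent-4-en-1-yl]oxy}methyl)-2,2-dimethyl-1,3-dioxolane (fragment 3), via alkenylzirconocene chloride 6 (not isolated)
Conditions: Cp2Zr(H)Cl (1.3 equiv), THF, rt, dark; then I2 (1.3 equiv), THF, 0 °C; aq. Na2S2O3/NaHCO3
Reagents that add atoms: iodine, II
Why: Hydrozirconation adds Zr–H syn across the terminal alkyne with zirconium on the terminal carbon and iodinolysis of the C–Zr bond goes with retention, which sets C4=C5 as E, while ether and acetal oxygens tolerate both reagents.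

Step 4
Reactants: 8 pent-1-yne
Product: 10 (E)-1-iodopent-1-ene (fragment 1), via (E)-pent-1-enylzirconocene chloride 9 (not isolated)
Conditions: 8 (1.2 equiv), Cp2Zr(H)Cl (1.0 equiv), CH2Cl2, 0 °C to rt, dark; then I2 (1.0 equiv), 0 °C; aq. Na2S2O3; pentane/silica plug, careful concentration, stored as a titrated Et2O solution
Reagents that add atoms: iodine, II
Why: The same syn hydrozirconation and stereoretentive iodinolysis should give the E-iodide that later becomes C8=C9, and handling the volatile product in solution avoids losses.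

Step 5
Reactants: 10 (E)-1-iodopent-1-ene; 11 acetylene (fragment 2); 7 (R)-4-({[(4E)-5-iodopent-4-en-1-yl]oxy}methyl)-2,2-dimethyl-1,3-dioxolane
Product: 16 (R)-4-({[(4E,6Z,8E)-dodeca-4,6,8-trien-1-yl]oxy}methyl)-2,2-dimethyl-1,3-dioxolane, via (E)-pent-1-enyllithium 12 (not isolated), via lithium bis[(E)-pent-1-enyl]cuprate 13 (not isolated), via lithium bis[(1Z,3E)-hepta-1,3-dienyl]cuprate 14 (not isolated), via (1Z,3E)-hepta-1,3-dienylzinc bromide 15 (not isolated)
Conditions: 10 (2.4 equiv), t-BuLi (4.8 equiv), Et2O, −78 °C; CuBr·SMe2 (1.2 equiv), −78 to −40 °C; HC≡CH (2.4 equiv, gas burette), −50 to −25 °C; Ar purge; then THF, ZnBr2 (2.4 equiv), Pd(PPh3)4 (5 mol %), 7 (1.0 equiv), −20 °C to rt, dark; aq. NH4Cl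
Reagents that add atoms: none
Why: Iodine–lithium exchange with retention gives 12, CuBr·SMe2 turns it into the homocuprate 13 of monovalent copper, each alkenyl–copper bond adds syn across one acetylene through a four-centre carbometalation to give 14 (new C7–C8 bond, C6=C7 necessarily Z), ZnBr2 passes the dienyl group to zinc (15), and zerovalent palladium inserts into the C–I bond of 7, takes up the dienyl group and reductively eliminates to form C5–C6. The closest known reaction type is the carbocupration of acetylene by lithium dialkenylcuprates followed by ZnBr2- and Pd(PPh3)4-mediated (Negishi-type) coupling of the alkenylcopper species with an alkenyl iodide. The step closes no ring and creates no stereocentre; the dioxolane carbon of 7 is a spectator. It needs exactly one acetylene insertion per alkenyl group and retention of both E geometries: the first is secured by the metered acetylene charge, the −25 °C ceiling and the purge before warming, the second by the stereospecific exchange, cupration, oxidative addition and reductive elimination. The substrate suits the step because 7 (the limiting partner) offers only ether and acetal oxygens to the organometallics and because the triene is formed at or below room temperature, well under the threshold of 6π electrocyclization or Z-to-E isomerization.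

Step 6
Reactants: 16 (R)-4-({[(4E,6Z,8E)-dodeca-4,6,8-trien-1-yl]oxy}methyl)-2,2-dimethyl-1,3-dioxolane
Product: 17 (2S)-3-{[(4E,6Z,8E)-dodeca-4,6,8-trien-1-yl]oxy}propane-1,2-diol (1-O-trienyl-sn-glycerol)
Conditions: AcOH–H2O–THF (4:1:1), 40 °C, Ar, dark; toluene co-evaporation below 30 °C
Reagents that add atoms: none
Why: Acid-catalysed hydrolysis of a terminal isopropylidene acetal proceeds in aqueous acetic acid, an acid too weak to protonate the triene, and no bond to the stereocentre is broken.

Step 7
Reactants: 17 (2S)-3-{[(4E,6Z,8E)-dodeca-4,6,8-trien-1-yl]oxy}propane-1,2-diol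
Product: 18 (2R)-3-{[(4E,6Z,8E)-dodeca-4,6,8-trien-1-yl]oxy}-2-hydroxypropyl acetate (3-O-acetyl-1-O-trienyl-sn-glycerol)
Conditions: immobilized Candida antarctica lipase B, vinyl acetate (3 equiv), MTBE, rt, dark; filter off the enzyme
Reagents that add atoms: vinyl acetate, CC(=O)OC=C
Why: Lipase-catalysed irreversible transesterification with an enol ester should acylate only the unhindered primary hydroxyl of the 1-O-alkylglycerol, and the neutral medium leaves the triene and the stereocentre alone (the descriptor changes to R only through the priority rules).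

Step 8
Reactants: 19 4-acetoxybenzoic acid
Product: 20 4-acetoxybenzoyl chloride
Conditions: (COCl)2 (1.3 equiv), DMF (cat.), CH2Cl2, 0 °C to rt; evaporate, use crude
Reagents that add atoms: oxalyl chloride, O=C(Cl)C(Cl)=O
Why: Acid chloride formation through the Vilsmeier-type chloroiminium species from DMF and oxalyl chloride runs at or below room temperature and does not touch the aryl acetate.

Step 9
Reactants: 18 (2R)-3-{[(4E,6Z,8E)-dodeca-4,6,8-trien-1-yl]oxy}-2-hydroxypropyl acetate; 20 4-acetoxybenzoyl chloride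
Product: 21 (2R)-1-(acetyloxy)-3-{[(4E,6Z,8E)-dodeca-4,6,8-trien-1-yl]oxy}propan-2-yl 4-(acetyloxy)benzoate
Conditions: 20 (1.3 equiv), pyridine (3 equiv), CH2Cl2, 0 °C to rt, dark; cold aq. citric acid work-up
Reagents that add atoms: none
Why: Einhorn-type acylation of the secondary alcohol by the aroyl chloride in pyridine breaks only the O–H bond (retention), and leaving out DMAP keeps the aryl acetate from acting as an acetyl donor.

Step 10
Reactants: 21 (2R)-1-(acetyloxy)-3-{[(4E,6Z,8E)-dodeca-4,6,8-trien-1-yl]oxy}propan-2-yl 4-(acetyloxy)benzoate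
Product: 22 (2S)-1-{[(4E,6Z,8E)-dodeca-4,6,8-trien-1-yl]oxy}-3-hydroxypropan-2-yl 4-hydroxybenzoate (target)
Conditions: immobilized Candida antarctica lipase B, EtOH (20 equiv), MTBE, rt, dark; filter; chromatography on neutral silica at about 5 °C
Reagents that add atoms: none
Why: Lipase-catalysed alcoholysis should remove the two unhindered acetates (primary alkyl and activated aryl) while the aroyl ester on the secondary carbinol is a very poor substrate for this enzyme, and the neutral medium suppresses migration of the aroyl group from O-2 to O-3.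

Compound list
1 | pent-4-yn-1-ol | OCCCC#C | starting material
2 | pent-4-yn-1-yl 4-methylbenzenesulfonate | Cc1ccc(cc1)S(=O)(=O)OCCCC#C | intermediate
3 | (R)-solketal, [(4R)-2,2-dimethyl-1,3-dioxolan-4-yl]methanol (2,3-O-isopropylidene-sn-glycerol) | OC[C@@H]1COC(C)(C)O1 | starting material
4 | sodium [(4R)-2,2-dimethyl-1,3-dioxolan-4-yl]methanolate | [Na+].[O-]C[C@@H]1COC(C)(C)O1 | intermediate
5 | (R)-2,2-dimethyl-4-[(pent-4-yn-1-yloxy)methyl]-1,3-dioxolane | C#CCCCOC[C@@H]1COC(C)(C)O1 | intermediate
6 | chlorobis(cyclopentadienyl)[(1E)-5-{[(4R)-2,2-dimethyl-1,3-dioxolan-4-yl]methoxy}pent-1-en-1-yl]zirconium | Cl[Zr](/C=C/CCCOC[C@@H]1COC(C)(C)O1)(C1C=CC=C1)C1C=CC=C1 | intermediate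
7 | (R)-4-({[(4E)-5-iodopent-4-en-1-yl]oxy}methyl)-2,2-dimethyl-1,3-dioxolane | I/C=C/CCCOC[C@@H]1COC(C)(C)O1 | intermediate
8 | pent-1-yne | CCCC#C | starting material
9 | chlorobis(cyclopentadienyl)[(1E)-pent-1-en-1-yl]zirconium | CCC/C=C/[Zr](Cl)(C1C=CC=C1)C1C=CC=C1 | intermediate
10 | (E)-1-iodopent-1-ene | CCC/C=C/I | intermediate
11 | acetylene | C#C | starting material
12 | (E)-pent-1-enyllithium | CCC/C=C/[Li] | intermediate
13 | lithium bis[(E)-pent-1-enyl]cuprate | [Li+].CCC/C=C/[Cu-]/C=C/CCC | intermediate
14 | lithium bis[(1Z,3E)-hepta-1,3-dienyl]cuprate | [Li+].CCC/C=C/C=C\[Cu-]/C=C\C=C\CCC | intermediate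
15 | (1Z,3E)-hepta-1,3-dienylzinc bromide | CCC/C=C/C=C\[Zn]Br | intermediate
16 | (R)-4-({[(4E,6Z,8E)-dodeca-4,6,8-trien-1-yl]oxy}methyl)-2,2-dimethyl-1,3-dioxolane | CCC/C=C/C=C\C=C\CCCOC[C@@H]1COC(C)(C)O1 | intermediate
17 | (2S)-3-{[(4E,6Z,8E)-dodeca-4,6,8-trien-1-yl]oxy}propane-1,2-diol | CCC/C=C/C=C\C=C\CCCOC[C@@H](O)CO | intermediate
18 | (2R)-3-{[(4E,6Z,8E)-dodeca-4,6,8-trien-1-yl]oxy}-2-hydroxypropyl acetate | CCC/C=C/C=C\C=C\CCCOC[C@@H](O)COC(C)=O | intermediate
19 | 4-acetoxybenzoic acid | CC(=O)Oc1ccc(cc1)C(=O)O | starting material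
20 | 4-acetoxybenzoyl chloride | CC(=O)Oc1ccc(cc1)C(Cl)=O | intermediate
21 | (2R)-1-(acetyloxy)-3-{[(4E,6Z,8E)-dodeca-4,6,8-trien-1-yl]oxy}propan-2-yl 4-(acetyloxy)benzoate | CCC/C=C/C=C\C=C\CCCOC[C@H](COC(C)=O)OC(=O)c1ccc(OC(C)=O)cc1 | intermediate
22 | (2S)-1-{[(4E,6Z,8E)-dodeca-4,6,8-trien-1-yl]oxy}-3-hydroxypropan-2-yl 4-hydroxybenzoate | CCC/C=C/C=C\C=C\CCCOC[C@H](CO)OC(=O)c1ccc(O)cc1 | target

Total step count: 10 steps.
Longest linear sequence: 8 steps (steps 1, 2, 3, 5, 6, 7, 9, 10, from pent-4-yn-1-ol).

Steps most likely to fail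

Step 5. A second acetylene may insert, or carbocupration may stay incomplete, so that chains one C2 unit too long or too short enter the coupling; homocoupling of the dienyl groups may also use up the reagent. The fallback sets out from 7 and 10 and comes back at 16. Sonogashira coupling of 7 with ethynyltrimethylsilane (PdCl2(PPh3)2, CuI, Et3N, THF, rt) should give the silylated enyne F1. K2CO3 in MeOH removes the silyl group to give the terminal enyne F2. A second Sonogashira coupling, with 10, gives the (4E,8E)-dien-6-yne F3. Cis-selective semireduction of the flanked triple bond with zinc dust activated by Cu(OAc)2 and AgNO3 in aqueous MeOH (Boland reduction) then gives 16 with the Z alkene at C6=C7.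

Step 10. The enzyme may cleave the phenolic acetate too slowly or begin to attack the secondary ester, and during a long reaction the aroyl group may migrate from O-2 to the freed O-3. The fallback sets out from 17 and comes back at 22. The primary hydroxyl is silylated selectively (TBSCl, imidazole, CH2Cl2, −20 °C) to the primary silyl ether F4. Acylation with 20 in pyridine–CH2Cl2 gives the silyl-protected acetoxybenzoate F5. Aminolysis with pyrrolidine (CH2Cl2, 0 °C) removes only the phenolic acetate to give the silyl-protected phenol F6; migration is impossible while O-3 is silylated. Et3N·3HF in THF at rt then cleaves the silyl ether to 22 under nearly neutral conditions.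

Step 9. Acylation without an acyl-transfer catalyst may stall, and on forcing the phenolic acetyl group may pass to the secondary hydroxyl or the primary acetyl group may wander to O-2. The fallback sets out from 18 and comes back at 22. 4-Hydroxybenzoic acid is bis-silylated (TBSCl, imidazole, DMF) to the silyl ester F7, and K2CO3 in aqueous THF–MeOH hydrolyses the silyl ester to 4-(tert-butyldimethylsilyloxy)benzoic acid F8, which holds no transferable acyl group. Steglich esterification of 18 with this acid (EDC·HCl, DMAP, CH2Cl2, 0 °C) gives the silyloxybenzoate F9. KHF2 in MeOH at rt cleaves only the aryl silyl ether to the phenol monoacetate F10. Lipase ethanolysis as in step 10, now of a single primary acetate, gives 22.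

Further compounds
F1 | step 5 | (R)-2,2-dimethyl-4-({[(4E)-7-(trimethylsilyl)hept-4-en-6-yn-1-yl]oxy}methyl)-1,3-dioxolane | C[Si](C)(C)C#C/C=C/CCCOC[C@@H]1COC(C)(C)O1
F2 | step 5 | (R)-4-({[(4E)-hept-4-en-6-yn-1-yl]oxy}methyl)-2,2-dimethyl-1,3-dioxolane | C#C/C=C/CCCOC[C@@H]1COC(C)(C)O1
F3 | step 5 | (R)-4-({[(4E,8E)-dodeca-4,8-dien-6-yn-1-yl]oxy}methyl)-2,2-dimethyl-1,3-dioxolane | CCC/C=C/C#C/C=C/CCCOC[C@@H]1COC(C)(C)O1
F4 | step 10 | (2R)-1-[(tert-butyldimethylsilyl)oxy]-3-{[(4E,6Z,8E)-dodeca-4,6,8-trien-1-yl]oxy}propan-2-ol | CCC/C=C/C=C\C=C\CCCOC[C@@H](O)CO[Si](C)(C)C(C)(C)C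
F5 | step 10 | (2R)-1-[(tert-butyldimethylsilyl)oxy]-3-{[(4E,6Z,8E)-dodeca-4,6,8-trien-1-yl]oxy}propan-2-yl 4-(acetyloxy)benzoate | CCC/C=C/C=C\C=C\CCCOC[C@H](CO[Si](C)(C)C(C)(C)C)OC(=O)c1ccc(OC(C)=O)cc1
F6 | step 10 | (2R)-1-[(tert-butyldimethylsilyl)oxy]-3-{[(4E,6Z,8E)-dodeca-4,6,8-trien-1-yl]oxy}propan-2-yl 4-hydroxybenzoate | CCC/C=C/C=C\C=C\CCCOC[C@H](CO[Si](C)(C)C(C)(C)C)OC(=O)c1ccc(O)cc1
F7 | step 9 | tert-butyldimethylsilyl 4-[(tert-butyldimethylsilyl)oxy]benzoate | CC(C)(C)[Si](C)(C)Oc1ccc(cc1)C(=O)O[Si](C)(C)C(C)(C)C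
F8 | step 9 | 4-[(tert-butyldimethylsilyl)oxy]benzoic acid | CC(C)(C)[Si](C)(C)Oc1ccc(cc1)C(=O)O
F9 | step 9 | (2R)-1-(acetyloxy)-3-{[(4E,6Z,8E)-dodeca-4,6,8-trien-1-yl]oxy}propan-2-yl 4-[(tert-butyldimethylsilyl)oxy]benzoate | CCC/C=C/C=C\C=C\CCCOC[C@H](COC(C)=O)OC(=O)c1ccc(O[Si](C)(C)C(C)(C)C)cc1
F10 | step 9 | (2R)-1-(acetyloxy)-3-{[(4E,6Z,8E)-dodeca-4,6,8-trien-1-yl]oxy}propan-2-yl 4-hydroxybenzoate | CCC/C=C/C=C\C=C\CCCOC[C@H](COC(C)=O)OC(=O)c1ccc(O)cc1
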